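A direct plan would take C1 from (R)-limonene and build the vinyl epoxy acid A1. It would close the ε-lactone first by acid-induced 7-exo epoxide opening at C12, then add C4–C8 by B-alkyl Suzuki coupling with the symmetric diiodide A2. The carbocycle would be closed last by Nozaki–Hiyama–Kishi coupling of the iodo aldehyde A3 at C3–C4.
Its weakest steps would be:
- the mono-coupling of A2, which would be statistical between two equal C–I bonds and would start from a regio-impure diiodide;
- the lactonisation of A1, which would combine an ionisable vinyl epoxide, a seven-membered closure and an acid-labile acetal;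
- the ring closure of A3, which would give both C3 epimers A4, so that oxidation to the enone A5 and a reagent-controlled reduction would follow, adding length but no complexity.

Both carbinols lie in one motif: C3(OH)–C2–C1(H)–C15=C17 and C11(O)–C10–C9H2–C8=C7 are bis-homoallylic alcohols, the retron of the nickel-catalysed homoallylation of an aldehyde by a 1,3-diene. Cutting C10–C11 and C2–C3 leaves (E)-β-ocimene (C3–C10, skipped E,E-diene ready-made), (S)-2-methylglycidol (C11–C13, C20, the one bought stereocentre), isoprene (C14, C1, C2, C15, C17) and CO (C16). The second homoallylation, the key step, closes the 14-membered ring at C2–C3, sets C1 and C3 together as the 1,3-anti pair and frees C3–OH directly; the lactone follows last by CO insertion onto the intact C12–OH. Statistical coupling, epoxide lactonisation and C3 correction have no counterpart.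

Key step: step 7

Assumption: cembrane numbering is used throughout (C1 = ring CH bearing C15; lactone C16(=O)–O–C12; C18, C19, C20 = methyls on C4, C8, C12), so the target is (1R,3R,4E,7E,11S,12R).

## Route

Step 1
Reactants: 1 (S)-2-methylglycidol
Product: 2 (2R)-2-methyloxirane-2-carbaldehyde
Conditions: (COCl)2, DMSO, CH2Cl2, −78 °C; Et3N, −78 → 0 °C; non-aqueous work-up, short-path distillation
Reagents that add atoms: none
Why: Swern oxidation stays basic and water-free, which suits a volatile acid-sensitive epoxy aldehyde; quaternary C12 cannot epimerise, and the S → R change is only a change of CIP priorities.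

Step 2
Reactants: 2 (2R)-2-methyloxirane-2-carbaldehyde; 3 (E)-β-ocimene (3 equiv)
Product: 4 (1S,4E)-4,8-dimethyl-1-[(2R)-2-methyloxiran-2-yl]nona-4,7-dien-1-ol
Conditions: Ni(acac)2 (10 mol %), Et3B (2.4 equiv), THF, rt
Reagents that add atoms: none
Why: Nickel-catalysed homoallylation of an aldehyde with a 1,3-diene joins the unsubstituted diene terminus C10 to C11 and puts the ethyl-derived hydride on C9, the C6 substituent stays syn on the η3-allyl so that C7=C8 stays E, and since the monodentate borane allows no chelate, Cornforth-type attack (C=O anti to the epoxide C–O, approach on the side away from the ring CH2) should give the erythro (11S) carbinol.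

Step 3
Reactants: 4 (1S,4E)-4,8-dimethyl-1-[(2R)-2-methyloxiran-2-yl]nona-4,7-dien-1-ol
Product: 6 (2E,5E,9S)-2,6-dimethyl-9-[(2R)-2-methyloxiran-2-yl]nona-2,5-diene-1,9-diol, via (2E,5E,9S)-9-hydroxy-2,6-dimethyl-9-[(2R)-2-methyloxiran-2-yl]nona-2,5-dienal 5 (not isolated)
Conditions: SeO2 (0.3 equiv), t-BuOOH (3 equiv), CH2Cl2, 0 °C → rt; then NaBH4, MeOH, 0 °C
Reagents that add atoms: tert-butyl hydroperoxide, CC(C)(C)OO (terminal oxidant; the oxygen is passed on by selenium dioxide, O=[Se]=O)
Why: Riley allylic oxidation (ene reaction, then [2,3] shift) attacks the terminal isopropylidene group at its E-methyl, which becomes C3 and fixes E-C4=C5, in preference to the internal olefin, and borohydride returns the over-oxidised enal to the alcohol.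

Step 4
Reactants: 6 (2E,5E,9S)-2,6-dimethyl-9-[(2R)-2-methyloxiran-2-yl]nona-2,5-diene-1,9-diol; 7 isoprene
Product: 10 (2E,5E,9S,10R)-2,6,10-trimethyl-13-methylidenepentadeca-2,5,14-triene-1,9,10-triol, via (2-methylidenebut-3-en-1-yl)potassium 8 (not isolated), via (2-methylidenebut-3-en-1-yl)lithium 9 (not isolated)
Conditions: 7, LiTMP, KOt-Bu, THF, −78 °C; LiBr; then 6 (pre-treated with n-BuLi, 2 equiv, −78 °C), −78 → −20 °C; aq. NH4Cl
Reagents that add atoms: none
Why: Superbase metallation of the isoprene methyl group followed by SN2 opening of the 2,2-disubstituted epoxide at its CH2 terminus C13 forms C13–C14; the two allyl termini are equivalent, so only the 2-substituted diene results, K → Li exchange lowers the basicity toward the doubly allylic C6–H, and the C12–O bond is untouched, so C12 keeps its configuration.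

Step 5
Reactants: 10 (2E,5E,9S,10R)-2,6,10-trimethyl-13-methylidenepentadeca-2,5,14-triene-1,9,10-triol
Product: 11 (2E,5E,9S,10R)-9,10-dihydroxy-2,6,10-trimethyl-13-methylidenepentadeca-2,5,14-trienal
Conditions: MnO2 (20 equiv), CH2Cl2, rt
Reagents that add atoms: none
Why: Manganese dioxide oxidises only the allylic primary alcohol, under neutral conditions that leave the skipped diene, the 1,3-diene and the saturated secondary and tertiary hydroxyls alone.

Step 6
Reactants: 11 (2E,5E,9S,10R)-9,10-dihydroxy-2,6,10-trimethyl-13-methylidenepentadeca-2,5,14-trienal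
Product: 12 (6R,7S,10E,13E)-6-hydroxy-6,10,14-trimethyl-3-methylidene-15-oxopentadeca-1,10,13-trien-7-yl acetate
Conditions: Ac2O (1.5 equiv), pyridine, DMAP (5 mol %), CH2Cl2, 0 °C
Reagents that add atoms: acetic anhydride, CC(=O)OC(C)=O
Why: DMAP-catalysed acetylation takes the secondary C11–OH and not the tertiary C12–OH, and the low temperature and short contact time keep the γ-acidic enal from moving into conjugation.

Step 7
Reactants: 12 (6R,7S,10E,13E)-6-hydroxy-6,10,14-trimethyl-3-methylidene-15-oxopentadeca-1,10,13-trien-7-yl acetate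
Product: 13 (1S,2R,5R,7R,8E,11E)-5-ethenyl-2,7-dihydroxy-2,8,12-trimethylcyclotetradeca-8,11-dien-1-yl acetate (cembrane numbering: 1R,3R,11S,12R)
Conditions: Ni(acac)2 (20 mol %), Et3B (4 equiv), THF, rt; 12 added over 12 h, final 2 mM
Reagents that add atoms: none
Why: Ni(0), formed from Ni(acac)2 and Et3B, binds the s-cis 2-alkyl-1,3-diene and the borane-activated enal and undergoes oxidative cyclisation, which forms C2–C3 and an oxanickelacycle whose η3-allyl spans C1–C15–C17; ethyl transfer from boron to nickel, β-hydride elimination (ethene) and reductive elimination then place H on C1, the allyl terminus next to the new bond, and leave the C15=C17 vinyl group. The closest known reactions are the nickel-catalysed homoallylation of aldehydes (enals included) with isoprene- and myrcene-type dienes, its cyclising version on ω-dienyl aldehydes, and nickel-catalysed reductive macrocyclisations of ynals; only the ring size is new here. One ring is closed, the 14-membered carbocycle, by attack of the terminal diene carbon C2 on the formyl carbon C3, both of which end up in the ring. C1 and C3 arise in the same nickelacycle, with the C4 alkenyl group pseudo-equatorial and H delivered to C1 from the nickel-bound face, which is the origin of the general 1,3-anti outcome, and (1R,3R) is the 1,3-anti pair along C4–C3–C2–C1–C15. The step needs attack at C2 rather than C17 (secured by the alkyl group on C1, as with isoprene), inertness of the two trisubstituted olefins (secured because they are not conjugated) and Re-face attack on C3=O relative to C11/C12. This last selectivity rests only on the chiral C9–C14 tether and on no neighbouring centre, so the two 1,3-anti diastereomers would be separated here if both form.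

Step 8
Reactants: 13 (1S,2R,5R,7R,8E,11E)-5-ethenyl-2,7-dihydroxy-2,8,12-trimethylcyclotetradeca-8,11-dien-1-yl acetate
Product: 14 (1S,2R,5R,7R,8E,11E)-7-[(tert-butyldimethylsilyl)oxy]-5-ethenyl-2-hydroxy-2,8,12-trimethylcyclotetradeca-8,11-dien-1-yl acetate
Conditions: TBSCl, imidazole, DMF, rt
Reagents that add atoms: tert-butyldimethylsilyl chloride, CC(C)(C)[Si](C)(C)Cl
Why: Silylation with TBSCl and imidazole takes the secondary allylic C3–OH and not the tertiary C12–OH, which blocks 5-exo oxypalladation in step 9 and δ-lactone formation in step 11.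

Step 9
Reactants: 14 (1S,2R,5R,7R,8E,11E)-7-[(tert-butyldimethylsilyl)oxy]-5-ethenyl-2-hydroxy-2,8,12-trimethylcyclotetradeca-8,11-dien-1-yl acetate
Product: 15 (1S,2R,5R,7R,8E,11E)-5-acetyl-7-[(tert-butyldimethylsilyl)oxy]-2-hydroxy-2,8,12-trimethylcyclotetradeca-8,11-dien-1-yl acetate
Conditions: PdCl2 (15 mol %), CuCl (1 equiv), O2 (1 atm), DMF/H2O 7:1, rt
Reagents that add atoms: water, O
Why: Tsuji–Wacker oxidation converts the only monosubstituted alkene into the methyl ketone (Markovnikov), the trisubstituted olefins bind Pd(II) too weakly to compete, and C1 is not exposed to base.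

Step 10
Reactants: 15 (1S,2R,5R,7R,8E,11E)-5-acetyl-7-[(tert-butyldimethylsilyl)oxy]-2-hydroxy-2,8,12-trimethylcyclotetradeca-8,11-dien-1-yl acetate
Product: 17 (1S,2R,5R,7R,8E,11E)-7-[(tert-butyldimethylsilyl)oxy]-2-hydroxy-5-(1-iodoethenyl)-2,8,12-trimethylcyclotetradeca-8,11-dien-1-yl acetate, via the N-(tert-butyldimethylsilyl)hydrazone of 15 16 (not isolated)
Conditions: (TBSNH)2, Sc(OTf)3 (1 mol %), CH2Cl2, rt; then I2, 1,1,3,3-tetramethylguanidine, THF, 0 °C
Reagents that add atoms: iodine, II
Why: Barton vinyl iodide synthesis in its N-silyl hydrazone form avoids free hydrazine and strong base, so the acetate next to the free C12–OH neither cleaves nor migrates, and proton loss from the unhindered CH3 gives the 1,1-disubstituted C15(I)=C17H2.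

Step 11
Reactants: 17 (1S,2R,5R,7R,8E,11E)-7-[(tert-butyldimethylsilyl)oxy]-2-hydroxy-5-(1-iodoethenyl)-2,8,12-trimethylcyclotetradeca-8,11-dien-1-yl acetate
Product: 18 3-O-(tert-butyldimethylsilyl) derivative of the target
Conditions: PdCl2(PPh3)2 (10 mol %), CO (1 atm), K2CO3, DMF, 60 °C, 5 mM
Reagents that add atoms: carbon monoxide, [C-]#[O+]
Why: Palladium-catalysed carbonylative lactonisation of a halo alcohol (oxidative addition at C15–I, CO insertion to the C16 acyl-palladium, capture by the only free hydroxyl) forms C15–C16 and C16–O and gives the α-methylene ε-lactone directly, and the C12–O bond is never broken, so C12 stays R.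

Step 12
Reactants: 18 3-O-(tert-butyldimethylsilyl) derivative of the target
Product: 19 target
Conditions: HF·pyridine, pyridine, THF, 0 °C → rt
Reagents that add atoms: none
Why: Buffered fluoride desilylation frees C3–OH without a basic nucleophile that could add to the exo-methylene group, cleave the acetate or start translactonisation.

## Compound list

1 | (S)-2-methylglycidol, [(2S)-2-methyloxiran-2-yl]methanol | OC[C@@]1(C)CO1 | starting material
2 | (2R)-2-methyloxirane-2-carbaldehyde | O=C[C@@]1(C)CO1 | intermediate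
3 | (E)-β-ocimene, (3E)-3,7-dimethylocta-1,3,6-triene | C=C/C(C)=C/CC=C(C)C | starting material
4 | (1S,4E)-4,8-dimethyl-1-[(2R)-2-methyloxiran-2-yl]nona-4,7-dien-1-ol | CC(C)=CC/C=C(\C)CC[C@H](O)[C@@]1(C)CO1 | intermediate
5 | (2E,5E,9S)-9-hydroxy-2,6-dimethyl-9-[(2R)-2-methyloxiran-2-yl]nona-2,5-dienal | O=C/C(C)=C/C/C=C(\C)CC[C@H](O)[C@@]1(C)CO1 | intermediate
6 | (2E,5E,9S)-2,6-dimethyl-9-[(2R)-2-methyloxiran-2-yl]nona-2,5-diene-1,9-diol | OC/C(C)=C/C/C=C(\C)CC[C@H](O)[C@@]1(C)CO1 | intermediate
7 | isoprene | C=CC(C)=C | starting material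
8 | (2-methylidenebut-3-en-1-yl)potassium | [K]CC(=C)C=C | intermediate
9 | (2-methylidenebut-3-en-1-yl)lithium | [Li]CC(=C)C=C | intermediate
10 | (2E,5E,9S,10R)-2,6,10-trimethyl-13-methylidenepentadeca-2,5,14-triene-1,9,10-triol | OC/C(C)=C/C/C=C(\C)CC[C@H](O)[C@](C)(O)CCC(=C)C=C | intermediate
11 | (2E,5E,9S,10R)-9,10-dihydroxy-2,6,10-trimethyl-13-methylidenepentadeca-2,5,14-trienal | O=C/C(C)=C/C/C=C(\C)CC[C@H](O)[C@](C)(O)CCC(=C)C=C | intermediate
12 | (6R,7S,10E,13E)-6-hydroxy-6,10,14-trimethyl-3-methylidene-15-oxopentadeca-1,10,13-trien-7-yl acetate | O=C/C(C)=C/C/C=C(\C)CC[C@H](OC(C)=O)[C@](C)(O)CCC(=C)C=C | intermediate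
13 | (1S,2R,5R,7R,8E,11E)-5-ethenyl-2,7-dihydroxy-2,8,12-trimethylcyclotetradeca-8,11-dien-1-yl acetate | C=C[C@H]1C[C@@H](O)/C(C)=C/C/C=C(\C)CC[C@H](OC(C)=O)[C@](C)(O)CC1 | intermediate
14 | (1S,2R,5R,7R,8E,11E)-7-[(tert-butyldimethylsilyl)oxy]-5-ethenyl-2-hydroxy-2,8,12-trimethylcyclotetradeca-8,11-dien-1-yl acetate | C=C[C@H]1C[C@@H](O[Si](C)(C)C(C)(C)C)/C(C)=C/C/C=C(\C)CC[C@H](OC(C)=O)[C@](C)(O)CC1 | intermediate
15 | (1S,2R,5R,7R,8E,11E)-5-acetyl-7-[(tert-butyldimethylsilyl)oxy]-2-hydroxy-2,8,12-trimethylcyclotetradeca-8,11-dien-1-yl acetate | CC(=O)[C@H]1C[C@@H](O[Si](C)(C)C(C)(C)C)/C(C)=C/C/C=C(\C)CC[C@H](OC(C)=O)[C@](C)(O)CC1 | intermediate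
16 | N-(tert-butyldimethylsilyl)hydrazone of 15 | CC(=NN[Si](C)(C)C(C)(C)C)[C@H]1C[C@@H](O[Si](C)(C)C(C)(C)C)/C(C)=C/C/C=C(\C)CC[C@H](OC(C)=O)[C@](C)(O)CC1 | intermediate
17 | (1S,2R,5R,7R,8E,11E)-7-[(tert-butyldimethylsilyl)oxy]-2-hydroxy-5-(1-iodoethenyl)-2,8,12-trimethylcyclotetradeca-8,11-dien-1-yl acetate | C=C(I)[C@H]1C[C@@H](O[Si](C)(C)C(C)(C)C)/C(C)=C/C/C=C(\C)CC[C@H](OC(C)=O)[C@](C)(O)CC1 | intermediate
18 | 3-O-(tert-butyldimethylsilyl) derivative of the target (1R,3R,4E,7E,11S,12R) | C=C1C(=O)O[C@]2(C)CC[C@@H]1C[C@@H](O[Si](C)(C)C(C)(C)C)/C(C)=C/C/C=C(\C)CC[C@@H]2OC(C)=O | intermediate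
19 | target (1R,3R,4E,7E,11S,12R) | C=C1C(=O)O[C@]2(C)CC[C@@H]1C[C@@H](O)/C(C)=C/C/C=C(\C)CC[C@@H]2OC(C)=O | target

## Step count and risks

Total step count: 12. Longest linear sequence: 12 steps (1 → 19).

Steps most likely to fail:

**Step 7.** Ring closure may lose to oligomerisation. Above all, the face of the aldehyde may be chosen poorly, because the centres that must bias it (C11, C12) are remote. The fallback hands facial control to a reagent after the event. It sets out from 13 as it leaves step 7, mixed with the other 1,3-anti product, the (1S,3S) diastereomer of 13 F1. The mixture would be treated under Sharpless kinetic resolution conditions (Ti(Oi-Pr)4, L-(+)-DIPT, t-BuOOH, 4 Å MS, CH2Cl2, −20 °C). The (3S)-allylic alcohol is the fast-reacting partner of L-(+)-tartrate and would be converted into the polar erythro 4,5-epoxy alcohol F2. The (3R)-configured 13 would be left, and the route is rejoined at 13.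

**Step 11.** Capture of the acyl-palladium species by the hindered tertiary hydroxyl through a seven-membered transition state may be too slow, so that reduction or decay of the vinyl-palladium species wins. The fallback separates carbonylation from ring closure. It sets out from 17, which would be hydroxycarbonylated (Pd(OAc)2, dppf, CO, K2CO3, DMF/H2O) to the acrylic acid F3. This acid would be closed onto C12–OH by Shiina lactonisation (MNBA, DMAP, toluene, slow addition). The route is rejoined at 18.

**Step 2.** Facial selectivity of the Cornforth type at C11 may be modest, and the epoxide may be opened under the Ni/Et3B conditions. The fallback sets C11 and C12 together by reagent control. It sets out from 3, which would be coupled under the same nickel conditions with methacrolein (an enal, the best substrate class) to give the racemic allylic alcohol (6E)-2,6,10-trimethylundeca-1,6,9-trien-3-ol F4. Sharpless kinetic resolution (Ti(Oi-Pr)4, L-(+)-DIPT, 0.45 equiv t-BuOOH, −20 °C) would epoxidise only its (S)-enantiomer, to the erythro epoxy alcohol. The route is rejoined at 4.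

## Further compounds

F1 | step 7 | (1S,2R,5S,7S,8E,11E)-5-ethenyl-2,7-dihydroxy-2,8,12-trimethylcyclotetradeca-8,11-dien-1-yl acetate (cembrane numbering 1S,3S,11S,12R) | C=C[C@@H]1C[C@H](O)/C(C)=C/C/C=C(\C)CC[C@H](OC(C)=O)[C@](C)(O)CC1
F2 | step 7 | 4,5-epoxide of F1 (cembrane numbering 1S,3S,4S,5S,7E,11S,12R) | C=C[C@@H]1C[C@H](O)[C@]2(C)O[C@H]2C/C=C(\C)CC[C@H](OC(C)=O)[C@](C)(O)CC1
F3 | step 11 | 2-[(1R,3R,4E,7E,11S,12R)-11-acetoxy-3-[(tert-butyldimethylsilyl)oxy]-12-hydroxy-4,8,12-trimethylcyclotetradeca-4,7-dien-1-yl]prop-2-enoic acid (cembrane numbering) | C=C(C(O)=O)[C@H]1C[C@@H](O[Si](C)(C)C(C)(C)C)/C(C)=C/C/C=C(\C)CC[C@H](OC(C)=O)[C@](C)(O)CC1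
F4 | step 2 | rac-(6E)-2,6,10-trimethylundeca-1,6,9-trien-3-ol | CC(C)=CC/C=C(\C)CCC(O)C(C)=C
A1 | direct plan | (3R)-3-{2-[(2S,3S)-3-ethenyl-2-methyloxiran-2-yl]ethyl}-5,5-dimethoxy-2-methylidenepentanoic acid | C=C[C@@H]1O[C@@]1(C)CC[C@H](CC(OC)OC)C(=C)C(O)=O
A2 | direct plan | (2E,5E)-2,6-diiodohepta-2,5-diene | C/C(I)=C\C/C=C(\C)I
A3 | direct plan | (1S,4E,7E)-8-iodo-4-methyl-1-[(2R,5R)-2-methyl-6-methylidene-7-oxo-5-(2-oxoethyl)oxepan-2-yl]nona-4,7-dien-1-yl acetate | C=C1C(=O)O[C@](C)(CC[C@@H]1CC=O)[C@@H](OC(C)=O)CC/C(C)=C/C/C=C(\C)I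
A4 | direct plan | the target and its C3 epimer (1R,11S,12R; 3RS) | C=C1C(=O)O[C@]2(C)CC[C@@H]1CC(O)/C(C)=C/C/C=C(\C)CC[C@@H]2OC(C)=O
A5 | direct plan | (1R,4E,7E,11S,12R)-11-acetoxy-3-oxocembra-4,7,15(17)-trien-16,12-olide | C=C1C(=O)O[C@]2(C)CC[C@@H]1CC(=O)/C(C)=C/C/C=C(\C)CC[C@@H]2OC(C)=O
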